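The runs were computed for substances that don't exist, noise included.

Monday's flask stood at 26.9% target on average from 6.00 min to 80.0 min, flat within the scatter, so in that flask nothing slow showed after the first reading.

| setting | Friday's | Wednesday's | Monday's | flask |
|---|---|---|---|---|
| substrate | 0.010 M (in portions, 3) | 0.015 M (in portions, 3) | 0.020 M (in portions, 3) | 0.020 M (in portions, 3) |
| partner | 2 equiv | 2 equiv | 1 equiv | 2.00 equiv |
| remark | run made earlier; portions every 6.0 s | run made earlier; portions every 6.0 s | run made earlier; portions every 6.0 s | the portions of substrate follow each other after 6.0 s, the first at the start |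
| time |  |  |  | 1.0 h |

| run | time / min | target / % |
|---|---|---|
| Friday's | 4.00 | 23.3 |
| Friday's | 12.0 | 31.7 |
| Friday's | 20.0 | 32.3 |
| Friday's | 30.0 | 30.7 |
| Friday's | 40.0 | 29.4 |
| Friday's | 60.0 | 31.0 |
| Friday's | 80.0 | 30.2 |
| Wednesday's | 6.00 | 35.7 |
| Wednesday's | 8.00 | 39.3 |
| Wednesday's | 12.0 | 40.1 |
| Wednesday's | 20.0 | 41.5 |
| Wednesday's | 30.0 | 39.4 |
| Wednesday's | 50.0 | 39.2 |
| Wednesday's | 80.0 | 43.3 |
| Monday's | 6.00 | 25.9 |
| Monday's | 10.0 | 27.4 |
| Monday's | 20.0 | 27.0 |
| Monday's | 40.0 | 27.6 |
| Monday's | 80.0 | 26.6 |

(each reading ± 1 percentage point)

- why nothing more happens at 1.0 h, or that something still does (it is still moving / all of the substrate has reacted / the partner has run out first / forward and back rates have come level)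
- the target standing at 1.0 h, as a percentage of the substrate charged

- the reaction counts as stopped when no species that holds the substrate changes by six tenths of a point or more over the second half of the time

You take over a flask that gets substrate in portions over partner. Work with what is left, reckoned from the charge by subtraction:

Monday: 73.1% left on each side of 0.020 M gives 25.2 /M

Wednesday, from 8.00 min on: 40.5% target on 0.015 M gives 28.4 /M

Their mean, 26.8 /M, a reading with the scatter of those runs, is the standing ratio: target divided by substrate side left times partner side left. For your flask I solve:

target share = ratio × charge × (substrate left) × (partner left) = 45.3%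

That is my reckoning for your flask, and it carries the same scatter. Do not trim the partner: Monday's flask, with the same substrate charge and 1 equiv, gave 26.9%. The readings do not show the partner itself.

The forecast says 45% and forward and back rates have come level: “This points to an equilibrium”.

The flask gives 45.5%, and the partner has run out first: partner stands at 0% of its charge at 1.00 h.

    substrate ⇌ open intermediate (K = 0.220, k = 0.0250 /s)
    partner → second intermediate (k = 0.00920 /s)
    open intermediate + second intermediate ⇌ target (K = 150 /M, k = 1.20 /M/s)

In this flask the partner side of the ratio is second intermediate, the partner's resting state, at 0.0309 M, and this flask's own ratio comes to 27.0 /M. What holds target down is its undoing into open intermediate and second intermediate: with that step taken away, target reaches >99.9% against 45.5%. The ratio reckons a neighbour flask with 8.00 equiv of partner at 79.4%, and that flask, its partner at 0%, gives 79.6%.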